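**Retrosynthetic overview**
1. Target 11 ⇐ O-desilylation of 10 ⇐ protodecarboxylation (ring C–CO2Me → C–H) of the β-resorcylate 8.
2. 8 ⇐ open-chain 3,5,7-triketo ester 6: the C2–C7 bond of 6 (C1–C6 of the benzoate) is made by intramolecular aldol condensation and aromatisation. The benzene ring is the only ring and is formed here.
3. 6 ⇐ Claisen bond C6–C7: trianion of methyl 3,5-dioxohexanoate (4) plus the silylated hydroxy ester 3.
4. 3 ⇐ acidic methanolysis and silylation of sophorolipid 1.
5. Feature on which the plan rests: the resorcinol ring with its C17 chain at C5 is a decarboxylated tetraketide. The chain C1'–C17', with the C8'=C9' Z alkene and the C16' S carbinol, is C2–C18 of (9Z,17S)-17-hydroxyoleic acid (the sophorolipid aglycone), whose C1 becomes the ring carbon carrying the chain.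

Key step: step 4

Assumption: commercial sophorolipid is a mixture of congeners (lactone and acid forms, partly acetylated, with minor chain variants). Compound 1 is drawn as the deacetylated acid form of the dominant (9Z,17S)-17-hydroxyoctadec-9-enoic aglycone. Acetates and the macrolactone are methanolysed in the same operation, and minor chain congeners are removed at the stage of ester 2 by chromatography (AgNO3-impregnated silica if needed). Methyl 3,5-dioxohexanoate is taken as a catalogue compound.

**Step 1**
Reactants: 1 sophorolipid, acid form (17-L-sophorosyloxyoleic acid)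
Product: 2 methyl (9Z,17S)-17-hydroxyoctadec-9-enoate
Conditions: HCl (1.25 M in MeOH), reflux; NaHCO3 work-up; SiO2 chromatography
Reagents that add atoms: methanol, CO
Why: Acid-catalysed methanolysis (Fischer glycoside cleavage and esterification) splits both glycosidic acetals and esterifies the carboxyl group, while the C17–O bond of the aglycone is never broken, so the S carbinol and the Z alkene should be carried over unchanged.

**Step 2**
Reactants: 2 methyl (9Z,17S)-17-hydroxyoctadec-9-enoate
Product: 3 methyl (9Z,17S)-17-[(tert-butyldimethylsilyl)oxy]octadec-9-enoate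
Conditions: TBSCl, imidazole, DMF, rt
Reagents that add atoms: tert-butyldimethylsilyl chloride, CC(C)(C)[Si](C)(C)Cl
Why: Standard imidazole-promoted silylation of a secondary alcohol masks the only acidic O–H before the polyanion chemistry and does not touch the stereocentre.

**Step 3**
Reactants: 3 methyl (9Z,17S)-17-[(tert-butyldimethylsilyl)oxy]octadec-9-enoate; 4 methyl 3,5-dioxohexanoate
Product: 6 methyl (15Z,23S)-23-[(tert-butyldimethylsilyl)oxy]-3,5,7-trioxotetracos-15-enoate, via trilithio methyl 3,5-dioxohexanoate 5 (not isolated)
Conditions: 4 (2.5 equiv), LDA (7.5 equiv), THF, 0 °C; then 3 (1 equiv), 0 °C → rt; cold 1 M HCl to pH 4–5; crude 6 taken on after a short silica plug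
Reagents that add atoms: none
Why: Claisen acylation of a β,δ-diketo ester trianion by an aliphatic ester takes place at the last-formed, most basic terminal carbanion (C6 of 4) and gives the 3,5,7-triketo ester; the excess trianion absorbs the proton that the more acidic product releases, and the silyl ether and the isolated alkene are inert to amide bases.

**Step 4**
Reactants: 6 methyl (15Z,23S)-23-[(tert-butyldimethylsilyl)oxy]-3,5,7-trioxotetracos-15-enoate
Product: 8 methyl 2,4-dihydroxy-6-[(8Z,16S)-16-[(tert-butyldimethylsilyl)oxy]heptadec-8-en-1-yl]benzoate, via cyclic aldol adduct 7 (not isolated)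
Conditions: 1 M aq KOH (4 equiv), THF, 0 °C → rt, Ar; then 1 M HCl to pH 4–5 at 0 °C
Reagents that add atoms: none
Why: Hydroxide converts 6 into its polyenolate, in which the most acidic carbon, C2 between the ester and the C3 ketone, adds to the C7 carbonyl; the cyclic β-hydroxy ketone 7 then loses water by E1cB and the resulting cyclohexenedione enolises twice to the benzenoid 8. The closest known reaction type is the biomimetic aldol cyclisation of 3,5,7-triketo esters to β-resorcylates, the laboratory counterpart of ring closure by alkylresorcinol synthases. The single ring is closed through the C2–C7 bond in the 6-(enolendo)-exo-trig mode. No lasting stereocentre is created: the two ring stereocentres of 7 are erased on aromatisation, and the C23 silyl ether and the Z alkene lie far from any enolisable position. The selectivity needed is aldol closure C2→C7 over Claisen closure C6→C1 (acylphloroglucinol), lactonisation to a 4-hydroxy-2-pyranone and the alternative aldol C8→C3; it should be secured by the methyl ester being a poor acyl acceptor, by the absence of chelating magnesium alkoxide media that favour the Claisen mode, and by C8 being far less acidic than C2. Aromatisation makes the aldol pathway irreversible, so the resorcylate is the thermodynamic sink.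

**Step 5**
Reactants: 8 methyl 2,4-dihydroxy-6-[(8Z,16S)-16-[(tert-butyldimethylsilyl)oxy]heptadec-8-en-1-yl]benzoate
Product: 10 5-[(8Z,16S)-16-[(tert-butyldimethylsilyl)oxy]heptadec-8-en-1-yl]benzene-1,3-diol, via resorcylic acid 9 (not isolated)
Conditions: KOH (2 M), MeOH/H2O 1:1 (degassed), reflux, Ar; then 1 M HCl to pH 4 at 0 °C
Reagents that add atoms: none
Why: Saponification gives the 2,4-dihydroxybenzoate, a vinylogous β-keto acid that is protonated at C1 and loses CO2 in hot aqueous alkali (protodecarboxylation of a β-resorcylic acid); the secondary alkyl silyl ether and the isolated Z alkene are inert to hydroxide, and any silyl ether lost here only anticipates step 6.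

**Step 6**
Reactants: 10 5-[(8Z,16S)-16-[(tert-butyldimethylsilyl)oxy]heptadec-8-en-1-yl]benzene-1,3-diol
Product: 11 Hansfordiol E, 5-[(8Z,16S)-16-hydroxyheptadec-8-en-1-yl]benzene-1,3-diol
Conditions: HF (48% aq), MeCN/THF, 0 °C → rt (polyethylene vessel)
Reagents that add atoms: none
Why: Fluoride-driven desilylation cleaves the Si–O bond only, so the C16' carbinol is released with retention, and the base-free medium spares the resorcinol and the Z alkene.

**Compound list**
1 | sophorolipid, acid form (17-L-sophorosyloxyoleic acid) | OC[C@H]1O[C@@H](O[C@@H](C)CCCCCC/C=C\CCCCCCCC(=O)O)[C@H](O[C@@H]2O[C@H](CO)[C@@H](O)[C@H](O)[C@H]2O)[C@@H](O)[C@@H]1O | starting material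
2 | methyl (9Z,17S)-17-hydroxyoctadec-9-enoate | C[C@H](O)CCCCCC/C=C\CCCCCCCC(=O)OC | intermediate
3 | methyl (9Z,17S)-17-[(tert-butyldimethylsilyl)oxy]octadec-9-enoate | C[C@H](O[Si](C)(C)C(C)(C)C)CCCCCC/C=C\CCCCCCCC(=O)OC | intermediate
4 | methyl 3,5-dioxohexanoate | COC(=O)CC(=O)CC(C)=O | starting material
5 | trilithio methyl 3,5-dioxohexanoate (trianion of 4) | [Li+].[Li+].[Li+].COC(=O)[CH-]C(=O)[CH-]C(=O)[CH2-] | intermediate (not isolated)
6 | methyl (15Z,23S)-23-[(tert-butyldimethylsilyl)oxy]-3,5,7-trioxotetracos-15-enoate (drawn as the triketo tautomer) | C[C@H](O[Si](C)(C)C(C)(C)C)CCCCCC/C=C\CCCCCCCC(=O)CC(=O)CC(=O)CC(=O)OC | intermediate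
7 | methyl 2-hydroxy-2-[(8Z,16S)-16-[(tert-butyldimethylsilyl)oxy]heptadec-8-en-1-yl]-4,6-dioxocyclohexane-1-carboxylate (cyclic aldol adduct; ring stereocentres undefined and transient) | C[C@H](O[Si](C)(C)C(C)(C)C)CCCCCC/C=C\CCCCCCCC1(O)CC(=O)CC(=O)C1C(=O)OC | intermediate (not isolated)
8 | methyl 2,4-dihydroxy-6-[(8Z,16S)-16-[(tert-butyldimethylsilyl)oxy]heptadec-8-en-1-yl]benzoate | C[C@H](O[Si](C)(C)C(C)(C)C)CCCCCC/C=C\CCCCCCCc1cc(O)cc(O)c1C(=O)OC | intermediate
9 | 2,4-dihydroxy-6-[(8Z,16S)-16-[(tert-butyldimethylsilyl)oxy]heptadec-8-en-1-yl]benzoic acid (resorcylic acid) | C[C@H](O[Si](C)(C)C(C)(C)C)CCCCCC/C=C\CCCCCCCc1cc(O)cc(O)c1C(=O)O | intermediate (not isolated)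
10 | 5-[(8Z,16S)-16-[(tert-butyldimethylsilyl)oxy]heptadec-8-en-1-yl]benzene-1,3-diol | C[C@H](O[Si](C)(C)C(C)(C)C)CCCCCC/C=C\CCCCCCCc1cc(O)cc(O)c1 | intermediate
11 | Hansfordiol E, 5-[(8Z,16S)-16-hydroxyheptadec-8-en-1-yl]benzene-1,3-diol | C[C@H](O)CCCCCC/C=C\CCCCCCCc1cc(O)cc(O)c1 | target

**Totals**
Total step count: 6. Longest linear sequence: 6 steps (1 → 11).

**Steps most likely to fail**

Step 3. The Claisen acylation may stall because the acidic triketo ester product, or the α-methylene of ester 3, transfers a proton to the trianion, so conversion of the valuable ester stays low. Fallback, setting out from 3: aminolysis with N,O-dimethylhydroxylamine hydrochloride and i-PrMgCl (THF, −20 °C) should give the Weinreb amide (9Z,17S)-17-[(tert-butyldimethylsilyl)oxy]-N-methoxy-N-methyloctadec-9-enamide F1. Acylation of trianion 5 (about 1.3 equiv) with F1 then proceeds through a chelated tetrahedral adduct that persists until the acidic quench, so no acidic product is present beside the trianion. The fallback returns to the route at 6.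

Step 4. The ring may close in the wrong mode (Claisen closure to the acylphloroglucinol, or O-acylation to the pyranone), or hydroxide may cleave the polyketone by retro-Claisen attack. Fallback, setting out from 3, replaces the ester terminus by a carboxylate, which cannot act as an acyl donor:
- Acylation of pentane-2,4-dione (deprotonated twice with LDA, THF, 0 °C, used in excess) with 3 should give the triketone (14Z,22S)-22-[(tert-butyldimethylsilyl)oxy]tricos-14-ene-2,4,6-trione F2.
- Threefold deprotonation of F2 with LDA, preferentially at the methyl terminus, and carboxylation with CO2 should give (15Z,23S)-23-[(tert-butyldimethylsilyl)oxy]-3,5,7-trioxotetracos-15-enoic acid F3.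
- In acetate buffer at about pH 5, F3 should cyclise by the same C2→C7 aldol mode directly to the resorcylic acid.
- The fallback returns to the route at 9, which is decarboxylated to 10 by heating as in the second half of step 5.

Step 5. Acyl–oxygen hydrolysis of the hydrogen-bonded, doubly ortho-substituted ester may be slow, and the resorcinolate may oxidise in hot alkali during a long reaction. Fallback, setting out from 8: non-hydrolytic SN2 O-demethylation with LiI in pyridine at reflux under argon gives the lithium salt of 9. After acidification, the free acid 9 is heated in DMF at about 120 °C to lose CO2. The fallback returns to the route at 10, and no compound outside the list is formed (F0).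

**Further compounds**
F1 | step 3 | (9Z,17S)-17-[(tert-butyldimethylsilyl)oxy]-N-methoxy-N-methyloctadec-9-enamide | C[C@H](O[Si](C)(C)C(C)(C)C)CCCCCC/C=C\CCCCCCCC(=O)N(C)OC
F2 | step 4 | (14Z,22S)-22-[(tert-butyldimethylsilyl)oxy]tricos-14-ene-2,4,6-trione | C[C@H](O[Si](C)(C)C(C)(C)C)CCCCCC/C=C\CCCCCCCC(=O)CC(=O)CC(C)=O
F3 | step 4 | (15Z,23S)-23-[(tert-butyldimethylsilyl)oxy]-3,5,7-trioxotetracos-15-enoic acid | C[C@H](O[Si](C)(C)C(C)(C)C)CCCCCC/C=C\CCCCCCCC(=O)CC(=O)CC(=O)CC(=O)O
F0 | step 5 | none | none
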